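The 2-aryl-2,3-dihydrobenzofuran with a carbon substituent at C3 is read as a flavanone that has lost one ring carbon. In a single operation a trivalent iodine oxidant moves the fused benzo carbon (chromanone C4a, later C3a) from the carbonyl carbon C4 to C3: the C3–C3a bond forms, the pyranone ring shrinks to the O1–C2–C3–C3a–C7a ring, and C4 is pushed outside the ring as a methyl ester, the handle for a later decarboxylative arylation. The precursor is (R)-6-bromo-2-[4-(tosyloxy)phenyl]chroman-4-one: the phenol is carried as an electron-poor tosylate so that the 2-aryl group neither migrates nor labilises the C2–O bond, and the bromide later joins the indane half.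

Key step: step 3

Remark (ligand sense): the R outcome of step 2 with (S)-t-BuPyOx and the S outcome of step 5 with (S)-BINAP are assigned by analogy with the closest substrate classes; the antipodal ligand is used if a model run shows the opposite sense.
Remark (supply): compound 9 is taken as a catalogue compound.
Shorthand in names: Ts = 4-methylbenzenesulfonyl (tosyl); Bpin = 4,4,5,5-tetramethyl-1,3,2-dioxaborolan-2-yl; Q = (E)-[(2S,3S)-2-(3,5-dimethoxyphenyl)-4,6-dimethoxy-3-(4-methoxyphenyl)-2,3-dihydro-1H-inden-1-ylidene]methyl.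

Step 1
Reactants: 1 4-hydroxyphenylboronic acid
Product: 2 4-(tosyloxy)phenylboronic acid
Conditions: TsCl (1.1 equiv), K2CO3 (2 equiv), acetone/H2O, 0 °C to rt; work-up at pH 4
Reagents that add atoms: p-toluenesulfonyl chloride, Cc1ccc(cc1)S(Cl)(=O)=O
Why: Sulfonylation of the phenol (Schotten–Baumann conditions) is faster than any reaction at the boronic acid and installs an electron-poor phenol mask that is stable to acid and oxidant, which the ring contraction needs.

Step 2
Reactants: 3 6-bromochromone; 2 4-(tosyloxy)phenylboronic acid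
Product: 4 (R)-6-bromo-2-[4-(tosyloxy)phenyl]chroman-4-one
Conditions: Pd(OCOCF3)2 (5 mol %), (S)-4-tert-butyl-2-(pyridin-2-yl)-4,5-dihydrooxazole [(S)-t-BuPyOx, 6 mol %], NH4PF6 (30 mol %), H2O (5 equiv), ClCH2CH2Cl, 60 °C
Reagents that add atoms: none
Why: Enantioselective palladium-catalysed conjugate addition of an arylboronic acid to a chromone: the cationic aryl–palladium(PyOx) species (divalent palladium throughout) adds across C2=C3 from the face left open by the tert-butyl oxazoline, protonolysis of the palladium enolate should give the R flavanone, and the aryl bromide and aryl tosylate stay untouched because no zerovalent palladium–phosphine species is present.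

Step 3
Reactants: 4 (R)-6-bromo-2-[4-(tosyloxy)phenyl]chroman-4-one
Product: 7 methyl (2R,3R)-5-bromo-2-[4-(tosyloxy)phenyl]-2,3-dihydrobenzofuran-3-carboxylate, via methyl enol ether 5 (not isolated), via iodanyl ketal 6 (not isolated)
Conditions: PhI(OAc)2 (1.2 equiv), conc. H2SO4 (1 equiv), HC(OMe)3, 0 °C to rt, dark
Reagents that add atoms: trimethyl orthoformate, COC(OC)OC
Why: Acid and orthoformate turn the ketone into methyl enol ether 5, the trivalent iodine electrophile adds to C3 on the face away from the C2 aryl while methanol caps C4 (ketal 6), and because the equatorial C3–I bond lies antiperiplanar to the C4–C4a bond the ring-A carbon C4a shifts from C4 to C3 as iodobenzene departs, the dimethoxycarbenium ion left at C4 collapsing to the methyl ester. The closest known reaction is the hypervalent-iodine (or thallium trinitrate) ring contraction of flavanones and chromanones in trimethyl orthoformate, a semipinacol-type 1,2-aryl shift. The five-membered O1–C2–C3–C3a–C7a ring is closed by contraction and not by cyclisation of a chain: C4a bonds to C3 through a bridged phenonium-like transition state (formally 3-exo-tet) while the old C4–C4a bond breaks in the same event. C2, set in step 2, is not touched; the new C3 centre is set by the C2 aryl (anti iodination followed by invertive shift gives trans), and any cis ester would drift to trans through the ester enol in the acid. The step needs the ring-A carbon to migrate in preference to the 2-aryl group (isoflavone) and to plain loss of hydrogen (flavone): the ring oxygen ortho to C4a activates the fused carbon, the bromide is meta to it and costs little, and the tosyloxy group makes the 2-aryl ring a poor migrating group, resists the oxidant and keeps the benzylic C2–O bond from ionising, so the enantiomeric purity should be kept.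

Step 4
Reactants: 8 2-bromo-3,5-dimethoxybenzaldehyde; 9 2-[1-(4-methoxyphenyl)vinyl]-4,4,5,5-tetramethyl-1,3,2-dioxaborolane
Product: 10 3,5-dimethoxy-2-[1-(4-methoxyphenyl)vinyl]benzaldehyde
Conditions: Pd(OAc)2 (2 mol %), SPhos (4 mol %), K3PO4 (3 equiv), toluene/H2O, 80 °C
Reagents that add atoms: none
Why: Suzuki–Miyaura coupling; the bulky biaryl phosphine allows oxidative addition and reductive elimination at the bromide flanked by CHO and OMe, and the non-enolisable aldehyde tolerates the phosphate base.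

Step 5
Reactants: 10 3,5-dimethoxy-2-[1-(4-methoxyphenyl)vinyl]benzaldehyde
Product: 11 (S)-4,6-dimethoxy-3-(4-methoxyphenyl)indan-1-one
Conditions: [Rh(cod)2]BF4 (5 mol %), (S)-BINAP (5.5 mol %), cod removed with H2 before the substrate is added, CH2Cl2, rt
Reagents that add atoms: none
Why: Rhodium–BINAP-catalysed enantioselective intramolecular hydroacylation of a 2-(1-arylvinyl)benzaldehyde: aldehyde C–H oxidative addition to monovalent rhodium, hydride transfer to the internal alkene carbon inside the chiral pocket sets C3 as S, and C–C reductive elimination closes the indanone with the carbonyl on the ring carbon meta to both methoxy groups.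

Step 6
Reactants: 11 (S)-4,6-dimethoxy-3-(4-methoxyphenyl)indan-1-one; 12 1-bromo-3,5-dimethoxybenzene
Product: 13 (2S,3S)-2-(3,5-dimethoxyphenyl)-4,6-dimethoxy-3-(4-methoxyphenyl)indan-1-one
Conditions: Pd(OAc)2 (5 mol %), P(t-Bu)3·HBF4 (10 mol %), NaOt-Bu (2.2 equiv), toluene, 70 °C
Reagents that add atoms: none
Why: Palladium-catalysed α-arylation of the ketone enolate (known on 3-arylindan-1-ones): the arylpalladium bromide exchanges with the sodium enolate and reductive elimination forms C2–aryl, the product rests as its enolate and is protonated on work-up to the more stable trans isomer, so C2 (S) is set by the untouched C3 centre, and crowding blocks a second arylation.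

Step 7
Reactants: 13 (2S,3S)-2-(3,5-dimethoxyphenyl)-4,6-dimethoxy-3-(4-methoxyphenyl)indan-1-one
Product: 14 2-{(E)-[(2S,3S)-2-(3,5-dimethoxyphenyl)-4,6-dimethoxy-3-(4-methoxyphenyl)-2,3-dihydro-1H-inden-1-ylidene]methyl}-4,4,5,5-tetramethyl-1,3,2-dioxaborolane (Q–Bpin)
Conditions: CH2(Bpin)2 (1.5 equiv), lithium 2,2,6,6-tetramethylpiperidide (LiTMP, 1.4 equiv), THF, 0 °C; then 13, −78 °C to rt
Reagents that add atoms: bis(pinacolato)borylmethane, CC1(C)OB(CB2OC(C)(C)C(C)(C)O2)OC1(C)C
Why: Boron–Wittig olefination of a ketone: the lithiated geminal bis(boronate) adds to C1 and syn elimination of the B–O pair leaves the alkenyl boronate; the E isomer is expected because the remaining Bpin group avoids the in-plane peri C7–H of ring A and lies on the C2 side, where the C2 aryl stands pseudo-axial, and any C2 epimerisation through the enolate returns the stable trans arrangement.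

Step 8
Reactants: 7 methyl (2R,3R)-5-bromo-2-[4-(tosyloxy)phenyl]-2,3-dihydrobenzofuran-3-carboxylate; 14 Q–Bpin
Product: 15 methyl (2R,3R)-5-Q-2-[4-(tosyloxy)phenyl]-2,3-dihydrobenzofuran-3-carboxylate
Conditions: PdCl2(dppf) (5 mol %), K3PO4 (3 equiv), 1,4-dioxane/H2O (10:1), 60 °C
Reagents that add atoms: none
Why: Suzuki–Miyaura coupling of an aryl bromide with an alkenyl boronate proceeds with retention of alkene geometry; this catalyst does not insert into the aryl tosylate, and the phosphate base can at worst epimerise the ester centre towards the trans isomer that is already present.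

Step 9
Reactants: 15 methyl (2R,3R)-5-Q-2-[4-(tosyloxy)phenyl]-2,3-dihydrobenzofuran-3-carboxylate
Product: 16 (2R,3R)-5-Q-2-[4-(tosyloxy)phenyl]-2,3-dihydrobenzofuran-3-carboxylic acid
Conditions: LiOH·H2O (3 equiv), THF/H2O (3:1), 0 °C to rt; then 1 M HCl
Reagents that add atoms: lithium hydroxide, [Li+].[OH-]
Why: Saponification of the methyl ester; ring opening from the ester enolate would be a retro-5-endo-trig elimination and is stereoelectronically disfavoured, the aryl tosylate needs hot hydroxide, and C3 is a centre that is erased in step 11 in any case.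

Step 10
Reactants: 16 (2R,3R)-5-Q-2-[4-(tosyloxy)phenyl]-2,3-dihydrobenzofuran-3-carboxylic acid
Product: 17 1,3-dioxoisoindolin-2-yl (2R,3R)-5-Q-2-[4-(tosyloxy)phenyl]-2,3-dihydrobenzofuran-3-carboxylate
Conditions: N-hydroxyphthalimide (1.1 equiv), N,N'-diisopropylcarbodiimide (1.1 equiv), DMAP (10 mol %), CH2Cl2, rt
Reagents that add atoms: N-hydroxyphthalimide, O=C1N(O)C(=O)c2ccccc12
Why: Carbodiimide (Steglich-type) esterification gives the redox-active N-acyloxyphthalimide under neutral conditions.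

Step 11
Reactants: 17 1,3-dioxoisoindolin-2-yl (2R,3R)-5-Q-2-[4-(tosyloxy)phenyl]-2,3-dihydrobenzofuran-3-carboxylate; 12 1-bromo-3,5-dimethoxybenzene
Product: 20 4-[(2R,3R)-3-(3,5-dimethoxyphenyl)-5-Q-2,3-dihydrobenzofuran-2-yl]phenyl 4-methylbenzenesulfonate, via (3,5-dimethoxyphenyl)magnesium bromide 18 (not isolated), via (3,5-dimethoxyphenyl)zinc chloride 19 (not isolated)
Conditions: 12 (3 equiv), Mg, LiCl, THF, rt; ZnCl2 (THF), 0 °C to rt; then added to 17, NiCl2·glyme (20 mol %), 4,4'-di-tert-butyl-2,2'-bipyridine (40 mol %), THF/DMF, rt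
Reagents that add atoms: none
Why: Nickel-catalysed decarboxylative cross-coupling of a secondary redox-active ester with an arylzinc (Negishi-type): single-electron transfer from low-valent nickel releases CO2 and phthalimide and leaves the benzylic C3 radical, which is captured by aryl–nickel and reductively eliminated on the face opposite the C2 aryl, so the trans (2R,3R) ring should be set by C2, while the trisubstituted alkene and the tosylate are spectators at room temperature.

Step 12
Reactants: 20 4-[(2R,3R)-3-(3,5-dimethoxyphenyl)-5-Q-2,3-dihydrobenzofuran-2-yl]phenyl 4-methylbenzenesulfonate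
Product: 21 4-[(2R,3R)-3-(3,5-dihydroxyphenyl)-5-{(E)-[(2S,3S)-2-(3,5-dihydroxyphenyl)-4,6-dihydroxy-3-(4-hydroxyphenyl)-2,3-dihydro-1H-inden-1-ylidene]methyl}-2,3-dihydrobenzofuran-2-yl]phenyl 4-methylbenzenesulfonate
Conditions: BBr3 (1 M in CH2Cl2, 14 equiv), CH2Cl2, −78 °C to rt; MeOH then H2O quench
Reagents that add atoms: none
Why: Lewis-acid demethylation of the seven aryl methyl ethers (bromide attacks the methyl group of each borane–ether adduct); the sulfonate is inert and, being electron-poor, keeps the benzylic C2–O bond of the dihydrobenzofuran from ionising, which protects that ring and its two stereocentres.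

Step 13
Reactants: 21 heptaphenol monotosylate (name as in step 12)
Product: 22 5-[(2R,3R)-5-{(E)-[(2S,3S)-2-(3,5-dihydroxyphenyl)-4,6-dihydroxy-3-(4-hydroxyphenyl)-2,3-dihydro-1H-inden-1-ylidene]methyl}-2-(4-hydroxyphenyl)-2,3-dihydrobenzofuran-3-yl]benzene-1,3-diol
Conditions: KOH (12 equiv), MeOH/H2O (degassed), 55 °C, Ar; then 1 M HCl to pH 4
Reagents that add atoms: none
Why: Hydroxide attacks sulfur of the aryl sulfonate and releases the phenoxide (sulfonate ester hydrolysis), no stereocentre and not the alkene being involved; oxygen is excluded because the polyphenolate is air-sensitive.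

Compound list
1 | 4-hydroxyphenylboronic acid | OB(O)c1ccc(O)cc1 | starting material
2 | 4-(tosyloxy)phenylboronic acid | Cc1ccc(cc1)S(=O)(=O)Oc1ccc(cc1)B(O)O | intermediate
3 | 6-bromochromone (6-bromo-4H-chromen-4-one) | O=c1ccoc2ccc(Br)cc12 | starting material
4 | (R)-6-bromo-2-[4-(tosyloxy)phenyl]chroman-4-one | Brc1ccc2c(c1)C(=O)C[C@H](c1ccc(OS(=O)(=O)c3ccc(C)cc3)cc1)O2 | intermediate
5 | (R)-6-bromo-4-methoxy-2-[4-(tosyloxy)phenyl]-2H-chromene | Brc1ccc2c(c1)C(OC)=C[C@H](c1ccc(OS(=O)(=O)c3ccc(C)cc3)cc1)O2 | intermediate (not isolated)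
6 | (2S,3S)-3-[acetoxy(phenyl)iodanyl]-6-bromo-4,4-dimethoxy-2-[4-(tosyloxy)phenyl]chromane (2,3-trans) | Brc1ccc2c(c1)C(OC)(OC)[C@@H]([I](OC(C)=O)c1ccccc1)[C@H](c1ccc(OS(=O)(=O)c3ccc(C)cc3)cc1)O2 | intermediate (not isolated)
7 | methyl (2R,3R)-5-bromo-2-[4-(tosyloxy)phenyl]-2,3-dihydrobenzofuran-3-carboxylate (trans) | Brc1ccc2c(c1)[C@@H](C(=O)OC)[C@H](c1ccc(OS(=O)(=O)c3ccc(C)cc3)cc1)O2 | intermediate
8 | 2-bromo-3,5-dimethoxybenzaldehyde | COc1cc(OC)c(Br)c(C=O)c1 | starting material
9 | 2-[1-(4-methoxyphenyl)vinyl]-4,4,5,5-tetramethyl-1,3,2-dioxaborolane | COc1ccc(cc1)C(=C)B1OC(C)(C)C(C)(C)O1 | starting material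
10 | 3,5-dimethoxy-2-[1-(4-methoxyphenyl)vinyl]benzaldehyde | COc1ccc(cc1)C(=C)c1c(OC)cc(OC)cc1C=O | intermediate
11 | (S)-4,6-dimethoxy-3-(4-methoxyphenyl)indan-1-one | COc1ccc([C@H]2c3c(OC)cc(OC)cc3C(=O)C2)cc1 | intermediate
12 | 1-bromo-3,5-dimethoxybenzene | COc1cc(Br)cc(OC)c1 | starting material
13 | (2S,3S)-2-(3,5-dimethoxyphenyl)-4,6-dimethoxy-3-(4-methoxyphenyl)indan-1-one (trans) | COc1ccc([C@H]2c3c(OC)cc(OC)cc3C(=O)[C@@H]2c2cc(OC)cc(OC)c2)cc1 | intermediate
14 | 2-{(E)-[(2S,3S)-2-(3,5-dimethoxyphenyl)-4,6-dimethoxy-3-(4-methoxyphenyl)-2,3-dihydro-1H-inden-1-ylidene]methyl}-4,4,5,5-tetramethyl-1,3,2-dioxaborolane | COc1ccc([C@H]2c3c(OC)cc(OC)cc3/C(=C/B3OC(C)(C)C(C)(C)O3)[C@@H]2c2cc(OC)cc(OC)c2)cc1 | intermediate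
15 | methyl (2R,3R)-5-{(E)-[(2S,3S)-2-(3,5-dimethoxyphenyl)-4,6-dimethoxy-3-(4-methoxyphenyl)-2,3-dihydro-1H-inden-1-ylidene]methyl}-2-[4-(tosyloxy)phenyl]-2,3-dihydrobenzofuran-3-carboxylate | COc1ccc([C@H]2c3c(OC)cc(OC)cc3/C(=C/c3ccc4c(c3)[C@@H](C(=O)OC)[C@H](c3ccc(OS(=O)(=O)c5ccc(C)cc5)cc3)O4)[C@@H]2c2cc(OC)cc(OC)c2)cc1 | intermediate
16 | (2R,3R)-5-{(E)-[(2S,3S)-2-(3,5-dimethoxyphenyl)-4,6-dimethoxy-3-(4-methoxyphenyl)-2,3-dihydro-1H-inden-1-ylidene]methyl}-2-[4-(tosyloxy)phenyl]-2,3-dihydrobenzofuran-3-carboxylic acid | COc1ccc([C@H]2c3c(OC)cc(OC)cc3/C(=C/c3ccc4c(c3)[C@@H](C(=O)O)[C@H](c3ccc(OS(=O)(=O)c5ccc(C)cc5)cc3)O4)[C@@H]2c2cc(OC)cc(OC)c2)cc1 | intermediate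
17 | 1,3-dioxoisoindolin-2-yl (2R,3R)-5-{(E)-[(2S,3S)-2-(3,5-dimethoxyphenyl)-4,6-dimethoxy-3-(4-methoxyphenyl)-2,3-dihydro-1H-inden-1-ylidene]methyl}-2-[4-(tosyloxy)phenyl]-2,3-dihydrobenzofuran-3-carboxylate | COc1ccc([C@H]2c3c(OC)cc(OC)cc3/C(=C/c3ccc4c(c3)[C@@H](C(=O)ON3C(=O)c5ccccc5C3=O)[C@H](c3ccc(OS(=O)(=O)c5ccc(C)cc5)cc3)O4)[C@@H]2c2cc(OC)cc(OC)c2)cc1 | intermediate
18 | (3,5-dimethoxyphenyl)magnesium bromide | COc1cc(OC)cc([Mg]Br)c1 | intermediate (not isolated)
19 | (3,5-dimethoxyphenyl)zinc chloride | COc1cc(OC)cc([Zn]Cl)c1 | intermediate (not isolated)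
20 | 4-[(2R,3R)-3-(3,5-dimethoxyphenyl)-5-{(E)-[(2S,3S)-2-(3,5-dimethoxyphenyl)-4,6-dimethoxy-3-(4-methoxyphenyl)-2,3-dihydro-1H-inden-1-ylidene]methyl}-2,3-dihydrobenzofuran-2-yl]phenyl 4-methylbenzenesulfonate | COc1ccc([C@H]2c3c(OC)cc(OC)cc3/C(=C/c3ccc4c(c3)[C@@H](c3cc(OC)cc(OC)c3)[C@H](c3ccc(OS(=O)(=O)c5ccc(C)cc5)cc3)O4)[C@@H]2c2cc(OC)cc(OC)c2)cc1 | intermediate
21 | 4-[(2R,3R)-3-(3,5-dihydroxyphenyl)-5-{(E)-[(2S,3S)-2-(3,5-dihydroxyphenyl)-4,6-dihydroxy-3-(4-hydroxyphenyl)-2,3-dihydro-1H-inden-1-ylidene]methyl}-2,3-dihydrobenzofuran-2-yl]phenyl 4-methylbenzenesulfonate | Oc1ccc([C@H]2c3c(O)cc(O)cc3/C(=C/c3ccc4c(c3)[C@@H](c3cc(O)cc(O)c3)[C@H](c3ccc(OS(=O)(=O)c5ccc(C)cc5)cc3)O4)[C@@H]2c2cc(O)cc(O)c2)cc1 | intermediate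
22 | 5-[(2R,3R)-5-{(E)-[(2S,3S)-2-(3,5-dihydroxyphenyl)-4,6-dihydroxy-3-(4-hydroxyphenyl)-2,3-dihydro-1H-inden-1-ylidene]methyl}-2-(4-hydroxyphenyl)-2,3-dihydrobenzofuran-3-yl]benzene-1,3-diol (CNP0184753.1) | Oc1ccc([C@H]2c3c(O)cc(O)cc3/C(=C/c3ccc4c(c3)[C@@H](c3cc(O)cc(O)c3)[C@H](c3ccc(O)cc3)O4)[C@@H]2c2cc(O)cc(O)c2)cc1 | target

Total step count: 13. Longest linear sequence: 10 steps (steps 4, 5, 6, 7, 8, 9, 10, 11, 12, 13, from 8 to 22).

Steps most likely to fail

Step 7 (boron–Wittig). Proton transfer from the acidic C2–H of the α-aryl ketone to the lithiated bis(boronate) may outrun carbonyl addition, and the B–O elimination may deliver part of the Z alkene. The fallback sets out from 13 and avoids a basic carbon nucleophile. Petasis methylenation (Cp2TiMe2, toluene, 65 °C) should give (2S,3S)-2-(3,5-dimethoxyphenyl)-4,6-dimethoxy-3-(4-methoxyphenyl)-1-methyleneindane F1 without touching C2. Cross-metathesis of F1 with vinylboronic acid pinacol ester (second-generation Hoveyda–Grubbs catalyst, toluene, 60 °C) should then place boron trans to ring A for steric reasons and return to the route at 14.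

Step 11 (decarboxylative arylation). The benzylic C3 radical may dimerise or be reduced before aryl–nickel captures it, and low-valent nickel may attack the aryl tosylate, all on the most valuable intermediate. The fallback changes the order of events and sets out from 7.
- Saponification (LiOH, THF/H2O) should give (2R,3R)-5-bromo-2-[4-(tosyloxy)phenyl]-2,3-dihydrobenzofuran-3-carboxylic acid F2.
- Carbodiimide coupling with N-hydroxyphthalimide should give its 1,3-dioxoisoindolin-2-yl ester F3.
- Iron-catalysed decarboxylative arylation with 19 (Fe(acac)3, 1,2-bis(diphenylphosphino)benzene, THF, rt), a catalyst that should leave aryl bromide and aryl tosylate alone, should give 4-[(2R,3R)-5-bromo-3-(3,5-dimethoxyphenyl)-2,3-dihydrobenzofuran-2-yl]phenyl 4-methylbenzenesulfonate F4, trans by the same steric argument.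
- Suzuki–Miyaura coupling of F4 with 14 under the conditions of step 8 comes back to the route at 20.

Step 3 (key ring contraction). The shift of the ring-A carbon competes with the 2-aryl shift, with dehydrogenation to the flavone and with α-oxygenation, and acid-promoted opening to the chalcone could erode the C2 configuration. The fallback keeps the same C4-to-C3 shift but triggers it from a carbene, and sets out from 4.
- Kinetic enolisation (LiN(SiMe3)2, THF, −78 °C) and trapping with CF3CO2CH2CF3 should give (2R)-6-bromo-3-(trifluoroacetyl)-2-[4-(tosyloxy)phenyl]chroman-4-one F5.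
- Detrifluoroacetylative diazo transfer (MsN3, Et3N, H2O, MeCN) should give (S)-6-bromo-3-diazo-2-[4-(tosyloxy)phenyl]chroman-4-one F6.
- Wolff rearrangement (350 nm light or PhCO2Ag/Et3N, MeOH) moves C4a to C3 and gives the ketene 4-[(2S)-5-bromo-3-(oxomethylidene)-2,3-dihydrobenzofuran-2-yl]phenyl 4-methylbenzenesulfonate F7.
- Methanol traps F7 as a mixture of 7 and its cis epimer, methyl (2R,3S)-5-bromo-2-[4-(tosyloxy)phenyl]-2,3-dihydrobenzofuran-3-carboxylate F8; DBU in toluene should equilibrate F8 to the trans ester, where the fallback rejoins the route at 7.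

Further compounds
F1 | step 7 | (2S,3S)-2-(3,5-dimethoxyphenyl)-4,6-dimethoxy-3-(4-methoxyphenyl)-1-methyleneindane | COc1ccc([C@H]2c3c(OC)cc(OC)cc3C(=C)[C@@H]2c2cc(OC)cc(OC)c2)cc1
F2 | step 11 | (2R,3R)-5-bromo-2-[4-(tosyloxy)phenyl]-2,3-dihydrobenzofuran-3-carboxylic acid | Brc1ccc2c(c1)[C@@H](C(=O)O)[C@H](c1ccc(OS(=O)(=O)c3ccc(C)cc3)cc1)O2
F3 | step 11 | 1,3-dioxoisoindolin-2-yl (2R,3R)-5-bromo-2-[4-(tosyloxy)phenyl]-2,3-dihydrobenzofuran-3-carboxylate | Brc1ccc2c(c1)[C@@H](C(=O)ON1C(=O)c3ccccc3C1=O)[C@H](c1ccc(OS(=O)(=O)c3ccc(C)cc3)cc1)O2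
F4 | step 11 | 4-[(2R,3R)-5-bromo-3-(3,5-dimethoxyphenyl)-2,3-dihydrobenzofuran-2-yl]phenyl 4-methylbenzenesulfonate | Brc1ccc2c(c1)[C@@H](c1cc(OC)cc(OC)c1)[C@H](c1ccc(OS(=O)(=O)c3ccc(C)cc3)cc1)O2
F5 | step 3 | (2R)-6-bromo-3-(trifluoroacetyl)-2-[4-(tosyloxy)phenyl]chroman-4-one (C3 not defined, enolised) | Brc1ccc2c(c1)C(=O)C(C(=O)C(F)(F)F)[C@H](c1ccc(OS(=O)(=O)c3ccc(C)cc3)cc1)O2
F6 | step 3 | (S)-6-bromo-3-diazo-2-[4-(tosyloxy)phenyl]chroman-4-one | Brc1ccc2c(c1)C(=O)C(=[N+]=[N-])[C@H](c1ccc(OS(=O)(=O)c3ccc(C)cc3)cc1)O2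
F7 | step 3 | 4-[(2S)-5-bromo-3-(oxomethylidene)-2,3-dihydrobenzofuran-2-yl]phenyl 4-methylbenzenesulfonate | Brc1ccc2c(c1)C(=C=O)[C@H](c1ccc(OS(=O)(=O)c3ccc(C)cc3)cc1)O2
F8 | step 3 | methyl (2R,3S)-5-bromo-2-[4-(tosyloxy)phenyl]-2,3-dihydrobenzofuran-3-carboxylate (cis) | Brc1ccc2c(c1)[C@H](C(=O)OC)[C@H](c1ccc(OS(=O)(=O)c3ccc(C)cc3)cc1)O2
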